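**Strategy**

In the oxolane ring (O-1, C-2 aryl, C-3 CH2OH, C-4 aroyl) C-2 is benzylic and bound to O-1, so the C-2–aryl bond is an aryl C-glycoside bond: it is made by Friedel–Crafts attack of 2,6-dimethoxyphenol on an oxolanyl cation. The cis groups at C-3 and C-4 are tied as a γ-lactone, so the cation is a cis-fused 3,7-dioxabicyclo[3.3.0]octane that is arylated on its convex face (2,3-trans). Its precursor, a monocyclic 5-menthyloxy-γ-butyrolactone whose bought acetal centre has relayed C-3 and C-4, rearranges to this bicycle in the same flask. Aryllithium opening of the lactone then unveils ketone and CH2OH.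

Key step: step 3

Assumption: (5S)-5-(d-menthyloxy)furan-2(5H)-one 1, the butenolide of the (+)-menthol series, is taken as a commercial compound ("d-menthyl" = (1S,2R,5S)-5-methyl-2-(propan-2-yl)cyclohexyl throughout).

**Route**

Step 1
Reactants: 1 (5S)-5-(d-menthyloxy)furan-2(5H)-one
Product: 2 (4R,5S)-4-(hydroxymethyl)-5-(d-menthyloxy)oxolan-2-one
Conditions: MeOH (solvent, degassed), Ph2CO (0.2 equiv), hν 350 nm, rt
Reagents that add atoms: methanol, CO
Why: Triplet benzophenone abstracts H from methanol and the nucleophilic hydroxymethyl radical adds to the β-carbon C-4 of the butenolide anti to the bulky C-5 menthyloxy group (photochemical Giese-type conjugate addition, known for 5-alkoxyfuranones), which should set C-4 as R by substrate control.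

Step 2
Reactants: 2 (4R,5S)-4-(hydroxymethyl)-5-(d-menthyloxy)oxolan-2-one
Product: 4 (3R,4R,5S)-3,4-bis(hydroxymethyl)-5-(d-menthyloxy)oxolan-2-one, via dilithium alkoxide-enolate 3 (not isolated)
Conditions: LDA (2.3 equiv), THF, −78 °C (2 added to the base); CH2O (gas, from cracked paraformaldehyde), −78 → −50 °C; AcOH, −78 °C
Reagents that add atoms: formaldehyde, C=O
Why: Double deprotonation gives 3, in which enolisation shields the lactone carbonyl from the neighbouring alkoxide, and the aldol addition to formaldehyde (hydroxymethylation of a lactone enolate) should occur anti to the C-4 substituent, setting C-3 as R (3,4-trans) by substrate control.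

Step 3
Reactants: 4 (3R,4R,5S)-3,4-bis(hydroxymethyl)-5-(d-menthyloxy)oxolan-2-one; 5 2,6-dimethoxyphenol
Product: 7 (3aR,4S,6aR)-4-(4-hydroxy-3,5-dimethoxyphenyl)tetrahydro-1H,3H-furo[3,4-c]furan-1-one, via bicyclic menthyl acetal 6 (not isolated)
Conditions: 5 (1.3 equiv), BF3·OEt2 (0.5 equiv), 4 Å MS, CH2Cl2, −20 °C → rt; then Et3N
Reagents that add atoms: none
Why: The Lewis acid opens the pseudo-ester acetal of 4: the CH2OH on C-3 adds to the menthyloxy-stabilised oxocarbenium carbon C-5 (5-exo-trig, closes the oxolane) and the freed carboxyl lactonises onto the CH2OH on C-4 (5-exo-trig, closes the γ-lactone), and because these two arms are trans on the old ring the new bicycle 6 can only be cis-fused. Loss of menthol from 6 gives a bicyclic oxocarbenium ion that is attacked by C-4 of phenol 5, followed by rearomatisation. The closest known reaction type is the Lewis-acid Friedel–Crafts C-arylation of lactol ethers and glycosyl donors by phenols (aryl C-glycoside synthesis). The new aryl-bearing stereocentre is set by substrate control, since the arene adds to the convex face of the cis-fused bicycle, anti to both ring-fusion bonds (4S, the 2,3-trans relation of the target). The step needs para-regioselectivity on the arene, secured by the OMe groups that block both ortho positions and by OH as the strongest director, and C- over O-arylation, secured because O-attack is reversible under the acid. It also needs kinetic control (low temperature, substoichiometric acid, amine quench) so that the electron-rich benzylic ether of 7 does not re-ionise.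

Step 4
Reactants: 8 4-bromo-2,6-dimethoxyphenol
Product: 9 (4-bromo-2,6-dimethoxyphenoxy)(tert-butyl)dimethylsilane
Conditions: TBSCl (1.2 equiv), imidazole (2.5 equiv), DMF, rt
Reagents that add atoms: tert-butyldimethylsilyl chloride, C[Si](C)(Cl)C(C)(C)C
Why: Imidazole-mediated O-silylation of the phenol (substitution at silicon) masks the acidic OH for the halogen–lithium exchange; no stereocentre is involved.

Step 5
Reactants: 7 (3aR,4S,6aR)-4-(4-hydroxy-3,5-dimethoxyphenyl)tetrahydro-1H,3H-furo[3,4-c]furan-1-one; 9 (4-bromo-2,6-dimethoxyphenoxy)(tert-butyl)dimethylsilane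
Product: 12 {4-[(tert-butyldimethylsilyl)oxy]-3,5-dimethoxyphenyl}[(3R,4R,5S)-5-(4-hydroxy-3,5-dimethoxyphenyl)-4-(hydroxymethyl)oxolan-3-yl]methanone, via aryllithium 10 (not isolated), via dilithium hemiketalate 11 (not isolated)
Conditions: 9 (2.4 equiv), n-BuLi (2.3 equiv), THF, −78 °C; then 7 in THF, −78 °C; AcOH in THF, −78 °C → rt
Reagents that add atoms: none
Why: Bromine–lithium exchange gives 10, of which one equivalent deprotonates the phenol of 7 and the second adds to the lactone carbonyl (acyl substitution of a lactone by an organolithium) to give the cyclic hemiketalate 11, which should not collapse at −78 °C and therefore neither takes up a second aryl nor enolises next to the ring-fusion stereocentre; protonation opens it to the hydroxy ketone with all three stereocentres untouched.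

Step 6
Reactants: 12 {4-[(tert-butyldimethylsilyl)oxy]-3,5-dimethoxyphenyl}[(3R,4R,5S)-5-(4-hydroxy-3,5-dimethoxyphenyl)-4-(hydroxymethyl)oxolan-3-yl]methanone
Product: 13 Ciwujiatone, (4-hydroxy-3,5-dimethoxyphenyl)[(3R,4R,5S)-5-(4-hydroxy-3,5-dimethoxyphenyl)-4-(hydroxymethyl)oxolan-3-yl]methanone
Conditions: TBAF (1.1 equiv), AcOH (1.2 equiv), THF, 0 °C
Reagents that add atoms: none
Why: Fluoride-mediated desilylation of the aryl silyl ether (the p-acylphenoxide is a good leaving group on silicon), with the acetic acid buffer keeping the medium non-basic so that the centre α to the ketone should not epimerise.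

**Compound list**

1 | (5S)-5-{[(1S,2R,5S)-5-methyl-2-(propan-2-yl)cyclohexyl]oxy}furan-2(5H)-one | O=C1C=C[C@@H](O[C@H]2C[C@@H](C)CC[C@@H]2C(C)C)O1 | starting material
2 | (4R,5S)-4-(hydroxymethyl)-5-(d-menthyloxy)oxolan-2-one (4,5-trans) | O=C1C[C@H](CO)[C@@H](O[C@H]2C[C@@H](C)CC[C@@H]2C(C)C)O1 | intermediate
3 | dilithium alkoxide-enolate of 2 | [Li]OC[C@H]1C=C(O[Li])O[C@@H]1O[C@H]2C[C@@H](C)CC[C@@H]2C(C)C | intermediate (not isolated)
4 | (3R,4R,5S)-3,4-bis(hydroxymethyl)-5-(d-menthyloxy)oxolan-2-one (3,4-trans, 4,5-trans) | O=C1[C@@H](CO)[C@H](CO)[C@@H](O[C@H]2C[C@@H](C)CC[C@@H]2C(C)C)O1 | intermediate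
5 | 2,6-dimethoxyphenol | COc1cccc(OC)c1O | starting material
6 | (3aR,6aR)-4-(d-menthyloxy)tetrahydro-1H,3H-furo[3,4-c]furan-1-one (cis-fused, both epimers at C-4) | O=C1OC[C@H]2[C@@H]1COC2O[C@H]3C[C@@H](C)CC[C@@H]3C(C)C | intermediate (not isolated)
7 | (3aR,4S,6aR)-4-(4-hydroxy-3,5-dimethoxyphenyl)tetrahydro-1H,3H-furo[3,4-c]furan-1-one (cis-fused, aryl exo) | O=C1OC[C@H]2[C@@H]1CO[C@@H]2c3cc(OC)c(O)c(OC)c3 | intermediate
8 | 4-bromo-2,6-dimethoxyphenol | COc1cc(Br)cc(OC)c1O | starting material
9 | (4-bromo-2,6-dimethoxyphenoxy)(tert-butyl)dimethylsilane | COc1cc(Br)cc(OC)c1O[Si](C)(C)C(C)(C)C | intermediate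
10 | {4-[(tert-butyldimethylsilyl)oxy]-3,5-dimethoxyphenyl}lithium | [Li]c1cc(OC)c(O[Si](C)(C)C(C)(C)C)c(OC)c1 | intermediate (not isolated)
11 | dilithium salt (hemiketal O and phenol O) of the bicyclic hemiketal formed by addition of 10 to the lactone carbonyl of 7 (both epimers at the ketal carbon) | [Li]OC1(c4cc(OC)c(O[Si](C)(C)C(C)(C)C)c(OC)c4)OC[C@H]2[C@@H]1CO[C@@H]2c3cc(OC)c(O[Li])c(OC)c3 | intermediate (not isolated)
12 | {4-[(tert-butyldimethylsilyl)oxy]-3,5-dimethoxyphenyl}[(3R,4R,5S)-5-(4-hydroxy-3,5-dimethoxyphenyl)-4-(hydroxymethyl)oxolan-3-yl]methanone | COc1cc(C(=O)[C@H]2CO[C@H](c3cc(OC)c(O)c(OC)c3)[C@H]2CO)cc(OC)c1O[Si](C)(C)C(C)(C)C | intermediate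
13 | Ciwujiatone, (4-hydroxy-3,5-dimethoxyphenyl)[(3R,4R,5S)-5-(4-hydroxy-3,5-dimethoxyphenyl)-4-(hydroxymethyl)oxolan-3-yl]methanone | COc1cc(C(=O)[C@H]2CO[C@H](c3cc(OC)c(O)c(OC)c3)[C@H]2CO)cc(OC)c1O | target

**Step count and risks**

Total step count: 6. Longest linear sequence: 5 (steps 1, 2, 3, 5, 6).

Steps most likely to fail:

1. Step 3. The electron-rich benzylic C–O bond of the product may re-ionise under the acid, which would erode the configuration at the new centre or let a second arene add with ring opening; the cascade may also stall at the acetal stage. The fallback sets out from 4 and comes back at 7, and replaces the acid/arene pair by a sulfone/aryl-metal pair. Warming 4 in aqueous acid (1 M HCl, THF, 40 °C) should bring about the same ring switch with hydrolysis to the bicyclic lactol F1. Benzenesulfinic acid (CaCl2, CH2Cl2) should convert it into the 4-phenylsulfonyl lactone F2. The arylzinc bromide F3, made from aryllithium 10 and ZnBr2, should then displace the sulfinate through the same oxocarbenium ion under non-protic conditions (THF, rt), again on the convex face, to give the O-silylated aryl lactone F4. Its less electron-rich ring should not re-ionise, and TBAF/AcOH should give 7.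

2. Step 2. The alkoxide may transfer the acyl group of the pseudo-ester to itself before enolisation, with loss of the menthyloxy acetal, or the aldolate may eliminate to the α-methylene lactone. The fallback sets out from 2 and comes back at 4, and uses a mono-anion instead of the dianion. Silylation of 2 (TBSCl, imidazole, DMF) should give the silyl ether F5. Its lithium enolate (LDA 1.1 equiv, THF, −78 °C) with gaseous formaldehyde should give the 3,4-trans hydroxymethyl lactone F6, and HF·pyridine (THF/pyridine, 0 °C) should give 4.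

3. Step 5. The aryllithium may act as a base at the carbon α to the lactone carbonyl, the lithium phenoxide of 7 may precipitate, or the hemiketalate may open and take up a second aryl. The fallback sets out from 7 and comes back at 13, and changes the acyl acceptor. Aminolysis of the lactone (MeNHOMe·HCl, Me3Al, CH2Cl2, 0 °C) should give the hydroxy Weinreb amide F7. Silylation of both hydroxyl groups (TBSCl, imidazole, DMF) should give the bis-silyl ether F8. Aryllithium 10 (1.2 equiv, THF, −78 °C) should give the tris-silylated ketone F9 through the stable N-methoxy chelate, and TBAF/AcOH should remove the three silyl groups to give 13.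

Further compounds
F1 | step 3 | (3aR,6aR)-4-hydroxytetrahydro-1H,3H-furo[3,4-c]furan-1-one (both epimers at C-4) | O=C1OC[C@H]2[C@@H]1COC2O
F2 | step 3 | (3aR,6aR)-4-(benzenesulfonyl)tetrahydro-1H,3H-furo[3,4-c]furan-1-one (both epimers at C-4) | O=C1OC[C@H]2[C@@H]1COC2S(=O)(=O)c3ccccc3
F3 | step 3 | {4-[(tert-butyldimethylsilyl)oxy]-3,5-dimethoxyphenyl}zinc bromide | Br[Zn]c1cc(OC)c(O[Si](C)(C)C(C)(C)C)c(OC)c1
F4 | step 3 | (3aR,4S,6aR)-4-{4-[(tert-butyldimethylsilyl)oxy]-3,5-dimethoxyphenyl}tetrahydro-1H,3H-furo[3,4-c]furan-1-one | O=C1OC[C@H]2[C@@H]1CO[C@@H]2c3cc(OC)c(O[Si](C)(C)C(C)(C)C)c(OC)c3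
F5 | step 2 | (4R,5S)-4-{[(tert-butyldimethylsilyl)oxy]methyl}-5-(d-menthyloxy)oxolan-2-one | O=C1C[C@H](CO[Si](C)(C)C(C)(C)C)[C@@H](O[C@H]2C[C@@H](C)CC[C@@H]2C(C)C)O1
F6 | step 2 | (3R,4R,5S)-4-{[(tert-butyldimethylsilyl)oxy]methyl}-3-(hydroxymethyl)-5-(d-menthyloxy)oxolan-2-one | O=C1[C@@H](CO)[C@H](CO[Si](C)(C)C(C)(C)C)[C@@H](O[C@H]2C[C@@H](C)CC[C@@H]2C(C)C)O1
F7 | step 5 | (3R,4R,5S)-5-(4-hydroxy-3,5-dimethoxyphenyl)-4-(hydroxymethyl)-N-methoxy-N-methyloxolane-3-carboxamide | CON(C)C(=O)[C@H]1CO[C@H](c2cc(OC)c(O)c(OC)c2)[C@H]1CO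
F8 | step 5 | (3R,4R,5S)-5-{4-[(tert-butyldimethylsilyl)oxy]-3,5-dimethoxyphenyl}-4-{[(tert-butyldimethylsilyl)oxy]methyl}-N-methoxy-N-methyloxolane-3-carboxamide | CON(C)C(=O)[C@H]1CO[C@H](c2cc(OC)c(O[Si](C)(C)C(C)(C)C)c(OC)c2)[C@H]1CO[Si](C)(C)C(C)(C)C
F9 | step 5 | {4-[(tert-butyldimethylsilyl)oxy]-3,5-dimethoxyphenyl}[(3R,4R,5S)-5-{4-[(tert-butyldimethylsilyl)oxy]-3,5-dimethoxyphenyl}-4-{[(tert-butyldimethylsilyl)oxy]methyl}oxolan-3-yl]methanone | COc1cc(C(=O)[C@H]2CO[C@H](c3cc(OC)c(O[Si](C)(C)C(C)(C)C)c(OC)c3)[C@H]2CO[Si](C)(C)C(C)(C)C)cc(OC)c1O[Si](C)(C)C(C)(C)C
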